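**Plan**
- Cuts (target numbered as the cyclohex-2-en-1-yl acetate; side chain primed): first the diene single bond C3′–C4′ (sp2–sp2 cross-coupling), then the ring bonds C1–C6 and C4–C5 together, a [4+2] cut.
- Enabling feature: the carbocycle has one alkene (C2=C3) that bears the C3 methyl and has the C1 oxygen allylic to it, with the C6 carbon substituent cis to that oxygen. This is the retron of an endo Diels–Alder reaction of a 1-silyloxy-3-methylbuta-1,3-diene with an acrylate; silyloxy (ortho) and methyl (para) direct the same regiochemistry.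
- Forward: ring by catalytic asymmetric Diels–Alder reaction; allylic oxidation at C4; ester → alkyne → (E)-2-iodo-1-methylvinyl; C4 ketone; C1 acetate; C5 hydroxyl by Rubottom oxidation; side chain joined last by Suzuki–Miyaura coupling.
- Stereochemistry: C1/C6 from the catalyst-controlled endo cycloaddition; C5 from the ring (oxidant anti to the C6 group); C6′ from methyl (S)-3-hydroxy-2-methylpropanoate; 2′E from syn-carboalumination, 4′E from Takai–Utimoto olefination, 7′Z from a salt-free Wittig reaction.

Key step: step 2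

Assumption: the (S)-oxazaborolidinium cation is taken to leave the Si face of C2 of bound methyl acrylate open to the diene (the usual α-C–H···O binding model for acrylates); if the opposite sense were found, the mirror-image catalyst would be used with no other change.

Step 1
Reactants: 1 3-methylbut-2-enal
Product: 2 tert-butyl(dimethyl){[(1E)-3-methylbuta-1,3-dien-1-yl]oxy}silane
Conditions: tBuMe2SiOTf, Et3N, Et2O, 0 °C → rt
Reagents that add atoms: tert-butyldimethylsilyl trifluoromethanesulfonate, CC(C)(C)[Si](C)(C)OS(=O)(=O)C(F)(F)F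
Why: Silyl dienol ether formation (O-silylation of the enal, then γ-deprotonation of the oxocarbenium ion by Et3N) should give mainly the (E)-enol ether, and any Z isomer is inert in step 2.

Step 2
Reactants: 2 tert-butyl(dimethyl){[(1E)-3-methylbuta-1,3-dien-1-yl]oxy}silane, 3 methyl acrylate
Product: 4 methyl (1R,2S)-2-{[tert-butyl(dimethyl)silyl]oxy}-4-methylcyclohex-3-ene-1-carboxylate
Conditions: [C24H25BNO]+[N(SO2CF3)2]− (20 mol%), made in situ from (S)-1-(2-methylphenyl)-3,3-diphenyltetrahydro-1H,3H-pyrrolo[1,2-c][1,3,2]oxazaborole and HN(SO2CF3)2; CH2Cl2, −78 → −40 °C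
Reagents that add atoms: none
Why: The cationic boron Lewis acid binds the ester carbonyl of 3 and lowers its LUMO, and diene 2 adds in a concerted, asynchronous, suprafacial [4+2] cycloaddition (catalytic enantioselective Diels–Alder reaction; closest known type: oxazaborolidinium-catalysed additions of acrylates to silyloxy dienes). The only ring formed is the six-membered carbocycle, closed by the cycloaddition itself, both σ-bonds being made at once from two separate components without a tether. Regioselectivity is needed and is secured twice by the substrate: the 1-silyloxy group (ortho rule) and the 3-methyl group (para rule) both put the largest HOMO coefficient on the CH2 terminus of 2, which bonds to the β-carbon of the acrylate, so the ester carbon ends up next to the silyloxy carbon. The cis relation of ester and silyloxy group (C1/C2) follows from the endo transition state of the (E)-dienol ether, which Lewis-acid catalysis reinforces. The absolute configuration comes from the catalyst, which shields the Re face of C2 of the bound acrylate so that the diene adds to the Si face, giving (1R,2S). The main hazard is acid-induced loss of the silyl group from 2, which low temperature and excess diene should limit.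

Step 3
Reactants: 4 methyl (1R,2S)-2-{[tert-butyl(dimethyl)silyl]oxy}-4-methylcyclohex-3-ene-1-carboxylate
Product: 5 methyl (1R,2S)-2-{[tert-butyl(dimethyl)silyl]oxy}-5-hydroxy-4-methylcyclohex-3-ene-1-carboxylate (both C5 epimers)
Conditions: SeO2 (cat.), tBuOOH, CH2Cl2, rt
Reagents that add atoms: tert-butyl hydroperoxide, CC(C)(C)OO (the oxygen atom is passed on through selenium dioxide, O=[Se]=O)
Why: Allylic oxidation by SeO2 (ene reaction, then [2,3]-sigmatropic shift of the allylseleninic acid) should place oxygen on the ring CH2 attached to the more substituted alkene carbon (C5) in preference to the methyl group and the hindered C2–H; the new carbinol centre becomes the ketone in step 6, so both epimers are carried on.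

Step 4
Reactants: 5 methyl (1R,2S)-2-{[tert-butyl(dimethyl)silyl]oxy}-5-hydroxy-4-methylcyclohex-3-ene-1-carboxylate
Product: 7 (4S,5S)-4-{[tert-butyl(dimethyl)silyl]oxy}-5-ethynyl-2-methylcyclohex-2-en-1-ol (both C1 epimers), via aldehyde 6 (not isolated)
Conditions: iBu2AlH, CH2Cl2, −78 °C; then MeOH, K2CO3, dimethyl (1-diazo-2-oxopropyl)phosphonate, −78 °C → rt
Reagents that add atoms: dimethyl (1-diazo-2-oxopropyl)phosphonate, COP(=O)(OC)C(=[N+]=[N-])C(C)=O
Why: The tetrahedral aluminium intermediate releases aldehyde 6 only on methanol quench, and the diazomethylphosphonate anion formed in situ then homologates it to the alkyne (Seyferth–Gilbert reaction in its Ohira–Bestmann form) without isolation, which should limit epimerisation at the formyl-bearing carbon and β-elimination of the silyloxy group.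

Step 5
Reactants: 7 (4S,5S)-4-{[tert-butyl(dimethyl)silyl]oxy}-5-ethynyl-2-methylcyclohex-2-en-1-ol
Product: 9 (4S,5S)-4-{[tert-butyl(dimethyl)silyl]oxy}-5-[(1E)-1-iodoprop-1-en-2-yl]-2-methylcyclohex-2-en-1-ol (both C1 epimers), via alkenylalane 8 (not isolated)
Conditions: Me3Al, (C5H5)2ZrCl2, ClCH2CH2Cl, 0 °C → rt; then I2, THF, −30 °C
Reagents that add atoms: trimethylaluminium, C[Al](C)C; iodine, II
Why: Zirconium-catalysed syn-methylalumination of the terminal alkyne (Negishi carboalumination) puts methyl on the internal carbon and aluminium on the terminus, and iodinolysis with retention should give the (E)-iodoalkene; the free hydroxyl is carried as its aluminium alkoxide.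

Step 6
Reactants: 9 (4S,5S)-4-{[tert-butyl(dimethyl)silyl]oxy}-5-[(1E)-1-iodoprop-1-en-2-yl]-2-methylcyclohex-2-en-1-ol
Product: 10 (4S,5S)-4-{[tert-butyl(dimethyl)silyl]oxy}-5-[(1E)-1-iodoprop-1-en-2-yl]-2-methylcyclohex-2-en-1-one
Conditions: Dess–Martin periodinane, CH2Cl2, 0 °C → rt
Reagents that add atoms: none
Why: Dess–Martin oxidation of the allylic alcohol should bring both C1 epimers to the same enone without touching the iodoalkene or the silyl ether.

Step 7
Reactants: 10 (4S,5S)-4-{[tert-butyl(dimethyl)silyl]oxy}-5-[(1E)-1-iodoprop-1-en-2-yl]-2-methylcyclohex-2-en-1-one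
Product: 11 (4S,5S)-4-hydroxy-5-[(1E)-1-iodoprop-1-en-2-yl]-2-methylcyclohex-2-en-1-one
Conditions: HF·pyridine, pyridine, THF, 0 °C → rt
Reagents that add atoms: none
Why: Buffered fluoride cleavage of the secondary silyl ether is non-basic, so the γ-hydroxy enone should not eliminate or epimerise.

Step 8
Reactants: 11 (4S,5S)-4-hydroxy-5-[(1E)-1-iodoprop-1-en-2-yl]-2-methylcyclohex-2-en-1-one
Product: 12 (1S,6S)-6-[(1E)-1-iodoprop-1-en-2-yl]-3-methyl-4-oxocyclohex-2-en-1-yl acetate
Conditions: Ac2O, pyridine, DMAP (cat.), CH2Cl2, 0 °C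
Reagents that add atoms: acetic anhydride, CC(=O)OC(C)=O
Why: Acylation of the only hydroxyl group (nucleophilic catalysis by DMAP) installs the acetate of the target before the second hydroxyl exists, so no selectivity between hydroxyls is needed.

Step 9
Reactants: 12 (1S,6S)-6-[(1E)-1-iodoprop-1-en-2-yl]-3-methyl-4-oxocyclohex-2-en-1-yl acetate
Product: 15 (1S,5R,6R)-5-hydroxy-6-[(1E)-1-iodoprop-1-en-2-yl]-3-methyl-4-oxocyclohex-2-en-1-yl acetate, via silyl dienol ether 13 (not isolated), via silyloxy ketone 14 (not isolated)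
Conditions: Me3SiOTf, Et3N, CH2Cl2, −78 → 0 °C; then 3-ClC6H4CO3H, CH2Cl2/hexane, −20 °C; then aq. citric acid, THF, 0 °C
Reagents that add atoms: 3-chloroperoxybenzoic acid, OOC(=O)c1cccc(Cl)c1; trimethylsilyl trifluoromethanesulfonate, C[Si](C)(C)OS(=O)(=O)C(F)(F)F (silicon only in 13 and 14)
Why: Rubottom oxidation: kinetic α′-enolisation gives the cross-conjugated 2-silyloxy diene (as with carvone-type enones), the peracid epoxidises this most electron-rich double bond on the face opposite to the adjacent C6 alkenyl and C1 acetoxy groups, and epoxide opening with silyl transfer followed by mild acid should give the α′-hydroxy ketone with the hydroxyl trans to the C6 substituent (5R).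

Step 10
Reactants: 16 methyl (2S)-3-hydroxy-2-methylpropanoate
Product: 17 methyl (2S)-3-{[tert-butyl(dimethyl)silyl]oxy}-2-methylpropanoate
Conditions: tBuMe2SiCl, imidazole, CH2Cl2, rt
Reagents that add atoms: tert-butyldimethylsilyl chloride, CC(C)(C)[Si](C)(C)Cl
Why: Standard silylation of the primary alcohol protects it through the reduction and the olefination.

Step 11
Reactants: 17 methyl (2S)-3-{[tert-butyl(dimethyl)silyl]oxy}-2-methylpropanoate
Product: 18 (2S)-3-{[tert-butyl(dimethyl)silyl]oxy}-2-methylpropanal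
Conditions: iBu2AlH, CH2Cl2, −78 °C
Reagents that add atoms: none
Why: Partial reduction of the ester stops at the aldehyde because the tetrahedral aluminium intermediate is stable at −78 °C; the α-stereocentre is not touched.

Step 12
Reactants: 18 (2S)-3-{[tert-butyl(dimethyl)silyl]oxy}-2-methylpropanal, 19 (3-methylbutyl)triphenylphosphonium bromide
Product: 21 tert-butyl{[(2R,3Z)-2,6-dimethylhept-3-en-1-yl]oxy}dimethylsilane, via phosphorus ylide 20 (not isolated)
Conditions: 19, NaN(SiMe3)2, THF, 0 °C; then 18, −78 °C → rt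
Reagents that add atoms: none
Why: Wittig reaction of a non-stabilised, lithium-free ylide goes through the kinetically favoured cis-oxaphosphetane and should give the (Z)-alkene, with the aldehyde consumed at −78 °C before it can epimerise.

Step 13
Reactants: 21 tert-butyl{[(2R,3Z)-2,6-dimethylhept-3-en-1-yl]oxy}dimethylsilane
Product: 22 (2R,3Z)-2,6-dimethylhept-3-en-1-ol
Conditions: Bu4NF, THF, 0 °C → rt
Reagents that add atoms: none
Why: Fluoride cleavage of the primary silyl ether leaves the alkene and the allylic stereocentre alone.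

Step 14
Reactants: 22 (2R,3Z)-2,6-dimethylhept-3-en-1-ol
Product: 23 (2R,3Z)-2,6-dimethylhept-3-enal
Conditions: Dess–Martin periodinane, CH2Cl2, 0 °C; crude aldehyde used at once
Reagents that add atoms: none
Why: Dess–Martin oxidation is neutral and fast, which should keep the α-stereocentre of this β,γ-unsaturated aldehyde from racemising or moving into conjugation.

Step 15
Reactants: 23 (2R,3Z)-2,6-dimethylhept-3-enal
Product: 24 2-[(1E,3S,4Z)-3,7-dimethylocta-1,4-dien-1-yl]-4,4,5,5-tetramethyl-1,3,2-dioxaborolane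
Conditions: CrCl2, 2-(dichloromethyl)-4,4,5,5-tetramethyl-1,3,2-dioxaborolane, LiI, THF, rt
Reagents that add atoms: 2-(dichloromethyl)-4,4,5,5-tetramethyl-1,3,2-dioxaborolane, ClC(Cl)B1OC(C)(C)C(C)(C)O1
Why: Takai–Utimoto olefination with the boryl-substituted geminal dichromium reagent should give the (E)-alkenylboronate under non-basic conditions, sparing the labile stereocentre (its descriptor changes to S only because the priorities change).

Step 16
Reactants: 15 (1S,5R,6R)-5-hydroxy-6-[(1E)-1-iodoprop-1-en-2-yl]-3-methyl-4-oxocyclohex-2-en-1-yl acetate, 24 2-[(1E,3S,4Z)-3,7-dimethylocta-1,4-dien-1-yl]-4,4,5,5-tetramethyl-1,3,2-dioxaborolane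
Product: 25 (1S,5R,6R)-5-hydroxy-3-methyl-4-oxo-6-[(2E,4E,6R,7Z)-6,10-dimethylundeca-2,4,7-trien-2-yl]cyclohex-2-en-1-yl acetate
Conditions: [1,1′-bis(diphenylphosphino)ferrocene]PdCl2·CH2Cl2 (cat.), K3PO4, THF/H2O, rt
Reagents that add atoms: none
Why: Suzuki–Miyaura coupling (oxidative addition of the iodoalkene to zerovalent palladium, base-assisted transmetalation, reductive elimination) joins the two sp2 carbons with retention of both alkene geometries, and the mild phosphate base at room temperature should spare the acetate and the α-ketol.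

**Compound list**
1 | 3-methylbut-2-enal | CC(C)=CC=O | starting material
2 | tert-butyl(dimethyl){[(1E)-3-methylbuta-1,3-dien-1-yl]oxy}silane | C=C(C)/C=C/O[Si](C)(C)C(C)(C)C | intermediate
3 | methyl acrylate (methyl prop-2-enoate) | C=CC(=O)OC | starting material
4 | methyl (1R,2S)-2-{[tert-butyl(dimethyl)silyl]oxy}-4-methylcyclohex-3-ene-1-carboxylate | CC(C)(C)[Si](C)(C)O[C@H]1C=C(C)CC[C@H]1C(=O)OC | intermediate
5 | methyl (1R,2S)-2-{[tert-butyl(dimethyl)silyl]oxy}-5-hydroxy-4-methylcyclohex-3-ene-1-carboxylate, both C5 epimers | CC(C)(C)[Si](C)(C)O[C@H]1C=C(C)C(O)C[C@H]1C(=O)OC | intermediate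
6 | (1R,2S)-2-{[tert-butyl(dimethyl)silyl]oxy}-5-hydroxy-4-methylcyclohex-3-ene-1-carbaldehyde, both C5 epimers | CC(C)(C)[Si](C)(C)O[C@H]1C=C(C)C(O)C[C@H]1C=O | intermediate (not isolated)
7 | (4S,5S)-4-{[tert-butyl(dimethyl)silyl]oxy}-5-ethynyl-2-methylcyclohex-2-en-1-ol, both C1 epimers | CC(C)(C)[Si](C)(C)O[C@H]1C=C(C)C(O)C[C@H]1C#C | intermediate
8 | (E)-alkenyl(dimethyl)alane from syn-methylalumination of 7, hydroxyl as its dimethylaluminium alkoxide | CC(C)(C)[Si](C)(C)O[C@H]1C=C(C)C(O[Al](C)C)C[C@H]1/C(C)=C/[Al](C)C | intermediate (not isolated)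
9 | (4S,5S)-4-{[tert-butyl(dimethyl)silyl]oxy}-5-[(1E)-1-iodoprop-1-en-2-yl]-2-methylcyclohex-2-en-1-ol, both C1 epimers | CC(C)(C)[Si](C)(C)O[C@H]1C=C(C)C(O)C[C@H]1/C(C)=C/I | intermediate
10 | (4S,5S)-4-{[tert-butyl(dimethyl)silyl]oxy}-5-[(1E)-1-iodoprop-1-en-2-yl]-2-methylcyclohex-2-en-1-one | CC(C)(C)[Si](C)(C)O[C@H]1C=C(C)C(=O)C[C@H]1/C(C)=C/I | intermediate
11 | (4S,5S)-4-hydroxy-5-[(1E)-1-iodoprop-1-en-2-yl]-2-methylcyclohex-2-en-1-one | O[C@H]1C=C(C)C(=O)C[C@H]1/C(C)=C/I | intermediate
12 | (1S,6S)-6-[(1E)-1-iodoprop-1-en-2-yl]-3-methyl-4-oxocyclohex-2-en-1-yl acetate | CC(=O)O[C@H]1C=C(C)C(=O)C[C@H]1/C(C)=C/I | intermediate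
13 | trimethylsilyl dienol ether of 12 (4-[(trimethylsilyl)oxy]cyclohexa-2,4-dien-1-yl acetate, other groups as in 12) | CC(=O)O[C@H]1C=C(C)C(O[Si](C)(C)C)=C[C@H]1/C(C)=C/I | intermediate (not isolated)
14 | 5-O-trimethylsilyl ether of 15 | CC(=O)O[C@H]1C=C(C)C(=O)[C@H](O[Si](C)(C)C)[C@H]1/C(C)=C/I | intermediate (not isolated)
15 | (1S,5R,6R)-5-hydroxy-6-[(1E)-1-iodoprop-1-en-2-yl]-3-methyl-4-oxocyclohex-2-en-1-yl acetate | CC(=O)O[C@H]1C=C(C)C(=O)[C@H](O)[C@H]1/C(C)=C/I | intermediate
16 | methyl (2S)-3-hydroxy-2-methylpropanoate | C[C@@H](CO)C(=O)OC | starting material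
17 | methyl (2S)-3-{[tert-butyl(dimethyl)silyl]oxy}-2-methylpropanoate | C[C@@H](CO[Si](C)(C)C(C)(C)C)C(=O)OC | intermediate
18 | (2S)-3-{[tert-butyl(dimethyl)silyl]oxy}-2-methylpropanal | C[C@@H](CO[Si](C)(C)C(C)(C)C)C=O | intermediate
19 | (3-methylbutyl)triphenylphosphonium bromide | CC(C)CC[P+](c1ccccc1)(c1ccccc1)c1ccccc1.[Br-] | starting material
20 | (3-methylbutylidene)triphenylphosphorane | CC(C)CC=P(c1ccccc1)(c1ccccc1)c1ccccc1 | intermediate (not isolated)
21 | tert-butyl{[(2R,3Z)-2,6-dimethylhept-3-en-1-yl]oxy}dimethylsilane | C[C@@H](CO[Si](C)(C)C(C)(C)C)/C=C\CC(C)C | intermediate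
22 | (2R,3Z)-2,6-dimethylhept-3-en-1-ol | C[C@@H](CO)/C=C\CC(C)C | intermediate
23 | (2R,3Z)-2,6-dimethylhept-3-enal | C[C@@H](C=O)/C=C\CC(C)C | intermediate
24 | 2-[(1E,3S,4Z)-3,7-dimethylocta-1,4-dien-1-yl]-4,4,5,5-tetramethyl-1,3,2-dioxaborolane | C[C@@H](/C=C/B1OC(C)(C)C(C)(C)O1)/C=C\CC(C)C | intermediate
25 | (1S,5R,6R)-5-hydroxy-3-methyl-4-oxo-6-[(2E,4E,6R,7Z)-6,10-dimethylundeca-2,4,7-trien-2-yl]cyclohex-2-en-1-yl acetate | CC(=O)O[C@H]1C=C(C)C(=O)[C@H](O)[C@H]1/C(C)=C/C=C/[C@H](C)/C=C\CC(C)C | target

Total step count: 16. Longest linear sequence: 10 steps (steps 1–9 and 16).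

**Steps most likely to fail**

Step 3 (allylic oxidation). Oxidation may go to the wrong allylic site (the ring methyl or the silyloxy-bearing carbon), run on to the enone, or stall. The fallback brings this oxygen in with the diene instead of by C–H oxidation; it sets out from 3 and comes back to the route at 5. (tert-Butyldimethylsilyloxy)acetaldehyde and 2-(triphenylphosphoranylidene)propanal (toluene, 80 °C) should give (E)-4-{[tert-butyl(dimethyl)silyl]oxy}-2-methylbut-2-enal F1. Ac2O, Et3N and DMAP should convert it by γ-deprotonation and O-acetylation into (1E,3E)-4-{[tert-butyl(dimethyl)silyl]oxy}-2-methylbuta-1,3-dien-1-yl acetate F2, whose Z isomers do not react further. Cycloaddition of F2 with 3 under the catalyst of step 2 should give methyl (1R,2S,5S)-5-(acetyloxy)-2-{[tert-butyl(dimethyl)silyl]oxy}-4-methylcyclohex-3-ene-1-carboxylate F3, the stronger silyloxy donor and the methyl group again placing the ester next to the silyl ether. K2CO3 in MeOH at 0 °C then removes the acetate and gives 5 as its 5S epimer.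

Step 9 (α′-hydroxylation). Enolisation may go toward the γ-carbon that bears the acetate, with loss of acetic acid, or the peracid may attack another alkene. The fallback replaces the enol ether oxidation by a manganese enolate acetoxylation; it sets out from 12 and comes back at 15. Mn(OAc)3·2H2O in benzene at reflux should acetoxylate the α′-position trans to the C6 substituent and give (1S,5R,6S)-6-[(1E)-1-iodoprop-1-en-2-yl]-3-methyl-4-oxocyclohex-2-ene-1,5-diyl diacetate F4. A lipase in pH 7 phosphate buffer should then hydrolyse only the activated α-ketol acetate to give 15.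

Step 16 (final coupling). The base may hydrolyse the acetate, epimerise the α-ketol carbon, or cause protodeboronation before transmetalation. The fallback is a base-free Stille coupling; it sets out from 23 and comes back at 25. CrCl2, Bu3SnCHBr2 and LiI in THF/DMF (chromium-mediated stannyl olefination) should give tributyl[(1E,3R,4Z)-3,7-dimethylocta-1,4-dien-1-yl]stannane F5. Coupling of F5 with 15 using Pd(PPh3)4, copper thiophene-2-carboxylate (CuO2CC4H3S) and Bu4N Ph2PO2 in DMF at rt should give 25.

**Further compounds**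
F1 | step 3 | (E)-4-{[tert-butyl(dimethyl)silyl]oxy}-2-methylbut-2-enal | CC(C)(C)[Si](C)(C)OC/C=C(\C)C=O
F2 | step 3 | (1E,3E)-4-{[tert-butyl(dimethyl)silyl]oxy}-2-methylbuta-1,3-dien-1-yl acetate | CC(=O)O/C=C(C)/C=C/O[Si](C)(C)C(C)(C)C
F3 | step 3 | methyl (1R,2S,5S)-5-(acetyloxy)-2-{[tert-butyl(dimethyl)silyl]oxy}-4-methylcyclohex-3-ene-1-carboxylate | CC(C)(C)[Si](C)(C)O[C@H]1C=C(C)[C@@H](OC(C)=O)C[C@H]1C(=O)OC
F4 | step 9 | (1S,5R,6S)-6-[(1E)-1-iodoprop-1-en-2-yl]-3-methyl-4-oxocyclohex-2-ene-1,5-diyl diacetate | CC(=O)O[C@H]1C=C(C)C(=O)[C@H](OC(C)=O)[C@H]1/C(C)=C/I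
F5 | step 16 | tributyl[(1E,3R,4Z)-3,7-dimethylocta-1,4-dien-1-yl]stannane | CCCC[Sn](CCCC)(CCCC)/C=C/[C@H](C)/C=C\CC(C)C
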